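I keep the books on the starting material, charged at 0.20 M, less than the 0.260 M of reagent, so it is the limiting reagent of the flask, and I count turnovers instead of hours.

    intermediate A ⇌ intermediate B (K1 = 2.4, k1 = 0.12 h⁻¹)
    starting material + reagent → intermediate A (k2 = 0.61 L mol⁻¹ h⁻¹)
    intermediate B → product (k3 = 0.25 h⁻¹)

starting material 0.20 M; reagent 0.260 M; time 25 h

- which holds at 25 h: what has brought the reaction to rest, or that it has not come to rest (the reagent has run out first / all of the starting material has reacted / forward and back rates have come level / it is still moving)
- conversion of starting material at 25 h
- amount of product at 25 h, in percent of the starting material charged

- the reaction counts as stopped when no species that holds the starting material changes by six tenths of a point or more over the second half of the time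
- run time (flask): 25 h

1. The step that joins starting material and reagent takes one of each, so in the flask the excess of reagent stays at 0.0600 M while both amounts fall.

2. The excess turnover count is 0.915: the rate constant of that step times the standing excess times the time. The ratio of reagent to starting material grows by the exponential of this count, so in the flask it climbs from 1.30 to 3.25.

3. The unreacted entry is the excess divided by that ratio less one, which is 13.4% of the charge, so I commit to a conversion of 86.6%.

4. Half the count gives 28.5% unreacted at half the time, so the starting material falls by 15 percentage points over the second half, and I enter the flask as still moving.

5. Product is reached through both intermediates, so I can book it no further than a bound: 86.6%.

The forecast answers "it is still moving", with conversion 86.6% and product 60.5%, holding that “no true equilibrium can halt the reaction”; its product is a figure where mine is a bound.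

The simulation gives "it is still moving", conversion 86.6% and product 60.9%, and at 25.0 h the flask still holds 17.4% of the charged starting material as intermediate A and 8.38% as intermediate B on the way to product. The neighbour flask, charged with 0.080 M of starting material, has a standing excess of 0.180 M, so its count is 2.75, larger than the 0.915 of the flask. The same entry leaves 4.51% of its starting material unreacted. Simulated, that neighbour flask reaches conversion 95.5% and product 68.2%, with intermediate A at 18.2% of its charged starting material.

(The constants used here belong to no real substance; the run is a simulation.)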